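## The problem

The target is a cis-fused decalin, numbered here as a labdane fragment: C1–C3 are the ring A methylenes, C4 carries the gem-dimethyl group, C5 is the ring-fusion CH, C6–C9 complete ring B, C10 is the methyl-bearing fusion carbon, C11–C14 are the enone chain, and β is the face of the C10 methyl group. Ring B carries six contiguous stereocentres (C5–C10), two of them fully substituted (C8, C10): H5, the C10 methyl, the C8 methyl, O7 and the C9 chain are β, whereas the O6 acetate and O8 are α. The C4 gem-dimethyl group fixes the shape: the fold with C4 axial on ring B would point a methyl group into ring B, so C4 stays equatorial, C1 hangs axially under ring B, and the β face is convex while the α face is shielded. C5 and C10 therefore have to be set first and absolutely. After that, external reagents can be expected on the β face, which suits the C9 chain, O7 and a hydride to a C6 ketone (O6 ends up α), but the tertiary O8 must reach the shielded α face from within the molecule. Fragile points are the acetate next to a free diol (acyl migration under base), the enone (oxa-Michael addition of O7, acidity at C9) and any C6 ketone, which makes C5 epimerisable. The key step rests on three features: the C5–C10 bond with syn H and CH3 and C9 on both carbons is what a carbene leaves on an alkene; the oxygenated C6 between C5 and the unit C7–C8(CH3)–C9 is one CO; and C5 lies between two fully substituted carbons (C4, C10), so a metal–C5 bond has no β-hydrogen.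

## Retrosynthesis

**Enone chain.** The C11=C12 bond of 23 is cut by cross-metathesis into the C9-vinyl diol acetate 21 and but-3-en-2-one 22. A Wittig route would pass through a C9 aldehyde that is β-hydroxylated and epimerisable, and carrying the enone earlier exposes it to O7 and to base. The cut removes the only base-sensitive function; the forward step must be E-selective and tolerate a free diol, which a neutral ruthenium carbene does.

**C7/C8 diol.** The C8–O bond of 21 is cut to the 7β,8β-epoxide 20, and 20 to the alkene 19. An enol-ether oxidation at C8 would need an electrophilic oxidant on the α face, next to the pseudoaxial O6 substituent and the axial C1 methylene. The epoxide reverses the roles: the peracid puts O7 on the open β face, and O8 then enters from the α side as a nucleophile at the tertiary carbon, with inversion, where the 6α-acetate is already waiting 1,3-diaxially. Two stereocentres and two oxygens are removed at once.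

**Protecting-group exchange and C7 deoxygenation.** 19 comes from alcohol 18 and silyl ether 17, and the C7–H bond of 17 from enol triflate 16. The acetate cannot be carried through cuprate and palladium chemistry (α-acyloxy ketone, allylic acetate), the silyl ether can. The triflate is the traceless form of the C7 carbonyl that activates C9.

**C9–C11 bond.** 16 is cut at C9–C11 to enone 14 and a vinyl cuprate, the enolate 15 being trapped on oxygen. Opening an 8,9-epoxide with a vinyl metal would require substitution at a neopentyl carbon; conjugate addition to a β-CH next to a quaternary carbon is routine. The forward step must deliver vinyl to the β face, which is both the convex face and the axial trajectory anti to the C1–C10 bond.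

**Oxidation level of C6 and C7.** 14 goes back by allylic C–H oxidation to 13, by desilylation to 12 and by reduction to ketone 11. C7 is the only ring allylic methylene of 13, so no directing group is needed. The C6 configuration is asked of a bulky hydride on the convex face of 11.

**Ring B (key cut).** The C5–C6 and C6–C7 bonds of 11 are cut, giving vinylcyclopropane 9 and carbon monoxide 10. Against aldol or Diels–Alder closures of ring B, this cut supplies C6 already oxygenated, leaves C7 activated and C8=C9 in place, and turns the cis fusion into a cyclopropane problem. The forward reaction must break C5–C9 rather than C9–C10 and keep C5 intact.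

**Isopropenyl group.** 9 comes from methyl ketone 8 (Wittig), 8 from Weinreb amide 7, and 7 from ester 6. Dehydrating a cyclopropyl carbinol would risk ring opening; the ketone/ylide route does not ionise the cyclopropylcarbinyl position.

**Cyclopropane.** The C5–C9 and C9–C10 bonds of 6 are cut to 1,3,3-trimethylcyclohexene 4 and ethyl diazoacetate 5. The alkene is achiral, so one chiral catalyst sets C5 and C10 in a single suprafacial event, and the exo ester is favoured because the endo position faces the gem-dimethyl group.

**Alkene.** 4 is reached from 2,2,6-trimethylcyclohexanone 1 through enol triflate 3. Acid dehydration of the corresponding alcohol would pass through a cation next to a quaternary carbon and invite methyl shifts; triflate reduction cannot rearrange.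

## Roads not taken

**Alternative 1:** The cut is the C9–C10 bond, with a sacrificial C2–C7 bond added so that ring B is folded back into a bicyclo[2.2.2]octene framework. In the forward sense the potassium alkoxide (KH, 18-crown-6) undergoes an anionic oxy-Cope shift and the C7 enolate is silylated to give the enol ether A1.
- Merits: the reaction class is dependable for cis-decalins, which the untested carbonylation of the chosen plan cannot claim. It sets the cis fusion and C9 with its carbon substituent in one event, where the chosen plan sets C9 later.
- Weak points for this target: A1 has no oxygen at C6 (a plain CH2), carries a superfluous C1=C2 alkene, and holds only one carbon of the side chain, so the enone must be grown through an epimerisable C9 aldehyde. The bridged carbinol itself needs an enantioselective bicyclooctenone synthesis and a face-selective addition of a trisubstituted alkenyl metal, and the C9 configuration depends on a boat transition state and on alkene geometry.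
- Comparison: the chosen plan brings the C6 oxygen with CO and reaches its ring B intermediate in seven steps from a commercial ketone.

**Alternative 2:** The cut runs through C1–C10 and C4–C5, so that ring A is made by a Diels–Alder addition of 4-methylpenta-1,3-diene A3 to one methyl-bearing alkene of 2,6-dimethyl-1,4-benzoquinone A2 under a chiral oxazaborolidinium Lewis acid, giving the enedione A4.
- Merits: two commodity reactants and one catalytic step give the cis-fused bicycle in absolute form, far shorter than the seven steps to 11. Ring B arrives with oxygen at C6 and a C7=C8 alkene.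
- Weak points: the diene has a Z-methyl on its terminus, so the s-cis rotamer is disfavoured and strong Lewis acids tend to polymerise it, and the bond to the fully substituted C4 must form next to the ring fusion. C9 is a ketone in A4, so the chain would enter by 1,2-addition followed by deoxygenation with control of H9. Two ketones must be told apart and ring A keeps an extra alkene.
- Comparison: the chosen plan delivers C9 as a β-CH of an enone, the right oxidation level for the chain, and does not depend on a reluctant diene.

**Alternative 3:** The cut is the C3–C4 bond. A C10-quaternised derivative of nopinone A5 (or its antipode, as the target demands) bearing a Z-vinylsilane chain is ionised by TiCl4 at the cyclobutane C4–C7 bond, and the vinylsilane closes ring A to give ketone A6.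
- Merits: the absolute configuration and the gem-dimethyl group come from the chiral pool, with no asymmetric catalyst; here the chosen plan is weaker, since it rests on an enantioselective cyclopropanation of a hindered alkene. The C8 ketone of A6 would also let a methyl nucleophile set the tertiary carbinol from the convex face, more direct than the epoxide inversion used here.
- Weak points: A6 has a single functional group in ring B. C6 is two carbons from it and unactivated, C9 would have to be alkylated between a ketone and a quaternary carbon, and C7 needs separate oxidation. Building the quaternary C10 on the pinane ketone and the cationic cascade itself add risk and steps.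
- Comparison: after its key step the chosen plan has C6 oxygenated, C7 activated and C8=C9 in place, so all four ring B positions can be addressed.

Key step: step 7

Assumption: a single antipode of the bis(oxazoline) ligand is taken for step 3; which one gives the (1S,6R,7S)-ester 6 on this alkene has to be assigned on the first run, both antipodes being commercial.

## Steps

Step 1
Reactants: 1 2,2,6-trimethylcyclohexanone
Product: 3 2,6,6-trimethylcyclohex-1-en-1-yl trifluoromethanesulfonate, via lithium enolate 2 (not isolated)
Conditions: LDA, THF, −78 → 0 °C; PhNTf2, 0 → 23 °C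
Reagents that add atoms: N-phenylbis(trifluoromethanesulfonimide), O=S(=O)(N(c1ccccc1)S(=O)(=O)C(F)(F)F)C(F)(F)F
Why: Enolate O-triflation; the ketone has only one enolisable position, so a single enol triflate can form.

Step 2
Reactants: 3 2,6,6-trimethylcyclohex-1-en-1-yl trifluoromethanesulfonate
Product: 4 1,3,3-trimethylcyclohexene
Conditions: Pd(OAc)2 (cat.), PPh3, Bu3N, HCO2H, DMF, 60 °C
Reagents that add atoms: none
Why: Palladium-catalysed formate reduction of an enol triflate; no cationic intermediate arises, so the skeleton next to the quaternary carbon cannot rearrange as it would in an acid dehydration.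

Step 3
Reactants: 4 1,3,3-trimethylcyclohexene; 5 ethyl diazoacetate
Product: 6 ethyl (1S,6R,7S)-1,5,5-trimethylbicyclo[4.1.0]heptane-7-carboxylate (exo ester)
Conditions: CuOTf·0.5C6H6 (2 mol %), t-Bu-bis(oxazoline) (2.4 mol %, one enantiomer, chosen to give 6), CH2Cl2, 25 °C, slow addition of 5
Reagents that add atoms: none
Why: Copper–bis(oxazoline) carbene transfer to a trisubstituted alkene; the suprafacial addition sets C5 and C10 (syn H and CH3) at once with the catalyst choosing the enantiotopic face, and the ester goes exo because the endo position faces the gem-dimethyl group.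

Step 4
Reactants: 6 ethyl (1S,6R,7S)-1,5,5-trimethylbicyclo[4.1.0]heptane-7-carboxylate
Product: 7 (1S,6R,7S)-N-methoxy-N,1,5,5-tetramethylbicyclo[4.1.0]heptane-7-carboxamide
Conditions: MeNHOMe·HCl, i-PrMgCl, THF, −20 → 0 °C
Reagents that add atoms: N,O-dimethylhydroxylamine hydrochloride, CNOC.Cl
Why: Direct aminolysis of the ester by the magnesium amide gives the Weinreb amide; the cyclopropane stereocentres are not touched.

Step 5
Reactants: 7 (1S,6R,7S)-N-methoxy-N,1,5,5-tetramethylbicyclo[4.1.0]heptane-7-carboxamide
Product: 8 1-[(1S,6R,7S)-1,5,5-trimethylbicyclo[4.1.0]heptan-7-yl]ethan-1-one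
Conditions: MeMgBr, THF, 0 °C
Reagents that add atoms: methylmagnesium bromide, C[Mg]Br
Why: Weinreb ketone synthesis; the chelated tetrahedral adduct stops at the ketone stage.

Step 6
Reactants: 8 1-[(1S,6R,7S)-1,5,5-trimethylbicyclo[4.1.0]heptan-7-yl]ethan-1-one
Product: 9 (1R,6R,7R)-1,5,5-trimethyl-7-(prop-1-en-2-yl)bicyclo[4.1.0]heptane (exo)
Conditions: Ph3PCH3Br, KOt-Bu, THF, 0 → 50 °C
Reagents that add atoms: methyltriphenylphosphonium bromide, C[P+](c1ccccc1)(c1ccccc1)c1ccccc1.[Br-]
Why: Wittig methylenation of a cyclopropyl methyl ketone; the cyclopropylcarbinyl position is never ionised, so the ring stays closed, and any base-induced epimerisation at C7 can only favour the exo isomer.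

Step 7
Reactants: 9 (1R,6R,7R)-1,5,5-trimethyl-7-(prop-1-en-2-yl)bicyclo[4.1.0]heptane; 10 carbon monoxide
Product: 11 (4aR,8aR)-3,4a,8,8-tetramethyl-4a,5,6,7,8,8a-hexahydronaphthalen-1(2H)-one (cis-4,4,8,10-tetramethyl-8-octalin-6-one, 5β-H, 10β-CH3)
Conditions: [Rh(CO)2Cl]2 (5 mol %), CO (1 atm), toluene, 90 °C
Reagents that add atoms: none
Why: Proposed new method: alkene-bound monovalent rhodium inserts into the proximal C5–C9 cyclopropane bond with retention at C5, giving a rhodacycle σ-bound to C5 and η3-bound to C9–C8–C7; CO then inserts into the Rh–C5 bond, again with retention, and acyl–allyl reductive elimination at the CH2 terminus C7 forms C6–C7. The closest known reaction type is the rhodium-catalysed [5+1] carbonylation of simple vinylcyclopropanes to β,γ-cyclohexenones, not yet shown on a ring-fused cyclopropane with a fully substituted carbon. Ring B closes as a six-membered ring by this reductive elimination from the acyl(allyl)rhodacycle, a formal [5+1] cycloaddition. No new stereocentre is made: C5 and C10 come from the cyclopropane, and because C5 keeps its configuration through both organometallic events the syn H5/CH3 pair of 9 becomes the cis ring fusion. The step needs cleavage of C5–C9 and not of C9–C10; C10 is fully substituted, so a Rh–C10 bond is harder to form, and the isopropenyl methyl keeps the s-cis rotamer needed for the π-allyl within reach. The Rh–C5 bond has no β-hydrogen, since C4 and C10 are both fully substituted, so the usual escape of such metallacycles to dienes is closed on the productive path. Neutral conditions and a temperature below that of the thermal homo-1,5-hydrogen shift protect the enolisable C5 centre and the β,γ-position of the alkene.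

Step 8
Reactants: 11 cis-4,4,8,10-tetramethyl-8-octalin-6-one
Product: 12 cis-4,4,8,10-tetramethyl-8-octalin-6α-ol
Conditions: LiBH(s-Bu)3, THF, −78 °C; then NaOH, H2O2, 0 °C
Reagents that add atoms: none
Why: Bulky hydride reduction from the convex β face (equatorial trajectory; the α face is covered by the axial C1 methylene) sets the 6α-alcohol, and at −78 °C hydride transfer outruns enolisation, so C5 and the alkene position stay as formed.

Step 9
Reactants: 12 cis-4,4,8,10-tetramethyl-8-octalin-6α-ol
Product: 13 6α-(tert-butyldimethylsilyloxy)-cis-4,4,8,10-tetramethyl-8-octalin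
Conditions: TBSOTf, 2,6-lutidine, CH2Cl2, 0 °C
Reagents that add atoms: tert-butyldimethylsilyl trifluoromethanesulfonate, CC(C)(C)[Si](C)(C)OS(=O)(=O)C(F)(F)F
Why: Silyl triflate silylation of a hindered secondary alcohol; the silyl ether, unlike an acetate, survives the cuprate and palladium steps ahead.

Step 10
Reactants: 13 6α-(tert-butyldimethylsilyloxy)-cis-4,4,8,10-tetramethyl-8-octalin
Product: 14 6α-(tert-butyldimethylsilyloxy)-cis-4,4,8,10-tetramethyl-8-octalin-7-one
Conditions: Rh2(cap)4 (dirhodium tetrakis(caprolactamate), 1 mol %), t-BuOOH, K2CO3, CH2Cl2, 23 °C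
Reagents that add atoms: tert-butyl hydroperoxide, CC(C)(C)OO
Why: Radical allylic C–H oxidation with t-BuOOH; C7 is the only ring allylic methylene (C10 bears no hydrogen) and the neopentyl C9 end of the allyl radical is shielded, so oxygen should enter at C7 and give the 8-en-7-one.

Step 11
Reactants: 14 6α-(tert-butyldimethylsilyloxy)-cis-4,4,8,10-tetramethyl-8-octalin-7-one
Product: 16 6α-(tert-butyldimethylsilyloxy)-9β-vinyl-cis-4,4,8,10-tetramethyl-7-octalin-7-yl trifluoromethanesulfonate, via magnesium enolate 15 (not isolated)
Conditions: CH2=CHMgBr (3 equiv), CuBr·SMe2 (1.5 equiv), THF, −78 → −40 °C; then Comins' reagent, −78 → 0 °C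
Reagents that add atoms: vinylmagnesium bromide, C=C[Mg]Br; N-(5-chloropyridin-2-yl)bis(trifluoromethanesulfonimide) (Comins' reagent), O=S(=O)(N(c1ccc(Cl)cn1)S(=O)(=O)C(F)(F)F)C(F)(F)F
Why: Cuprate conjugate addition followed by O-triflation of the regiodefined enolate; the vinyl group enters C9 axially on the convex β face, anti to the axial C1–C10 bond, and so ends up cis to the C10 methyl group, while C8 stays trigonal.

Step 12
Reactants: 16 6α-(tert-butyldimethylsilyloxy)-9β-vinyl-cis-4,4,8,10-tetramethyl-7-octalin-7-yl trifluoromethanesulfonate
Product: 17 6α-(tert-butyldimethylsilyloxy)-9β-vinyl-cis-4,4,8,10-tetramethyl-7-octalin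
Conditions: Pd(OAc)2 (5 mol %), PPh3, Bu3N, HCO2H, DMF, 60 °C
Reagents that add atoms: none
Why: Palladium-catalysed formate reduction of the enol triflate removes the C7 oxygen that served to activate C9 and leaves the C7=C8 alkene; the allylic silyl ether is a poor leaving group, so no π-allyl pathway opens.

Step 13
Reactants: 17 6α-(tert-butyldimethylsilyloxy)-9β-vinyl-cis-4,4,8,10-tetramethyl-7-octalin
Product: 18 9β-vinyl-cis-4,4,8,10-tetramethyl-7-octalin-6α-ol
Conditions: Bu4NF, THF, 40 °C
Reagents that add atoms: none
Why: Fluoride desilylation; at this stage the molecule holds no base-sensitive group.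

Step 14
Reactants: 18 9β-vinyl-cis-4,4,8,10-tetramethyl-7-octalin-6α-ol
Product: 19 9β-vinyl-cis-4,4,8,10-tetramethyl-7-octalin-6α-yl acetate
Conditions: Ac2O, Et3N, DMAP (cat.), CH2Cl2, 23 °C
Reagents that add atoms: acetic anhydride, CC(=O)OC(C)=O
Why: DMAP-catalysed acetylation places the acetate on O6 while it is the only hydroxyl group, which settles the later question of which oxygen is acylated and puts an internal nucleophile 1,3 to C8.

Step 15
Reactants: 19 9β-vinyl-cis-4,4,8,10-tetramethyl-7-octalin-6α-yl acetate
Product: 20 7β,8β-epoxy-9β-vinyl-cis-4,4,8,10-tetramethyldecalin-6α-yl acetate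
Conditions: mCPBA, NaHCO3, CH2Cl2, 0 °C
Reagents that add atoms: 3-chloroperoxybenzoic acid, OOC(=O)c1cccc(Cl)c1
Why: Prilezhaev epoxidation, selective for the trisubstituted C7=C8 alkene over the vinyl group; the α face carries the pseudoaxial allylic acetate and the axial C1 methylene 1,3 to C8, so the peracid should add from the β face and set O7 β.

Step 16
Reactants: 20 7β,8β-epoxy-9β-vinyl-cis-4,4,8,10-tetramethyldecalin-6α-yl acetate
Product: 21 7β,8α-dihydroxy-9β-vinyl-cis-4,4,8,10-tetramethyldecalin-6α-yl acetate (8β-CH3)
Conditions: HClO4 (cat.), aqueous THF, 0 → 23 °C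
Reagents that add atoms: water, O
Why: Acid-catalysed epoxide hydrolysis at the tertiary carbon with inversion, which is also the trans-diaxial mode of opening, gives 8α-OH and 8β-CH3 and leaves the C7–O bond untouched; the 6α-acetate lies 1,3-diaxial to the rear of C8 and can assist as a bridging acetoxonium ion, which water returns to the secondary acetate, and a trans-diaxial 6,7-relationship bars migration to O7.

Step 17
Reactants: 21 7β,8α-dihydroxy-9β-vinyl-cis-4,4,8,10-tetramethyldecalin-6α-yl acetate; 22 but-3-en-2-one
Product: 23 (E)-4-[(5R,6R,7S,8S,9R,10S)-6-acetoxy-7,8-dihydroxy-4,4,8,10-tetramethyl-cis-decalin-9-yl]but-3-en-2-one (6α-OAc, 7β-OH, 8α-OH, 9β chain)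
Conditions: second-generation Hoveyda–Grubbs catalyst (10 mol %), 22 (10 equiv), CH2Cl2, 40 °C
Reagents that add atoms: none
Why: Olefin cross-metathesis of a terminal alkene with an electron-poor partner gives the E-enone under neutral conditions that tolerate the free diol and the acetate; installing the enone last keeps it away from every basic step.

## Compound list

1 | 2,2,6-trimethylcyclohexanone (racemic) | CC1CCCC(C)(C)C1=O | starting material
2 | lithium 2,6,6-trimethylcyclohex-1-en-1-olate | CC1=C([O-])C(C)(C)CCC1.[Li+] | intermediate (not isolated)
3 | 2,6,6-trimethylcyclohex-1-en-1-yl trifluoromethanesulfonate | CC1=C(OS(=O)(=O)C(F)(F)F)C(C)(C)CCC1 | intermediate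
4 | 1,3,3-trimethylcyclohexene | CC1=CC(C)(C)CCC1 | intermediate
5 | ethyl diazoacetate | CCOC(=O)C=[N+]=[N-] | starting material
6 | ethyl (1S,6R,7S)-1,5,5-trimethylbicyclo[4.1.0]heptane-7-carboxylate | CCOC(=O)[C@H]1[C@@H]2C(C)(C)CCC[C@]12C | intermediate
7 | (1S,6R,7S)-N-methoxy-N,1,5,5-tetramethylbicyclo[4.1.0]heptane-7-carboxamide | CON(C)C(=O)[C@H]1[C@@H]2C(C)(C)CCC[C@]12C | intermediate
8 | 1-[(1S,6R,7S)-1,5,5-trimethylbicyclo[4.1.0]heptan-7-yl]ethan-1-one | CC(=O)[C@H]1[C@@H]2C(C)(C)CCC[C@]12C | intermediate
9 | (1R,6R,7R)-1,5,5-trimethyl-7-(prop-1-en-2-yl)bicyclo[4.1.0]heptane | C=C(C)[C@H]1[C@@H]2C(C)(C)CCC[C@]12C | intermediate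
10 | carbon monoxide | [C-]#[O+] | starting material
11 | (4aR,8aR)-3,4a,8,8-tetramethyl-4a,5,6,7,8,8a-hexahydronaphthalen-1(2H)-one (cis-4,4,8,10-tetramethyl-8-octalin-6-one) | C1=C(C)CC(=O)[C@@H]2C(C)(C)CCC[C@@]21C | intermediate
12 | cis-4,4,8,10-tetramethyl-8-octalin-6α-ol | C1=C(C)C[C@H](O)[C@@H]2C(C)(C)CCC[C@@]21C | intermediate
13 | 6α-(tert-butyldimethylsilyloxy)-cis-4,4,8,10-tetramethyl-8-octalin | C1=C(C)C[C@H](O[Si](C)(C)C(C)(C)C)[C@@H]2C(C)(C)CCC[C@@]21C | intermediate
14 | 6α-(tert-butyldimethylsilyloxy)-cis-4,4,8,10-tetramethyl-8-octalin-7-one | C1=C(C)C(=O)[C@H](O[Si](C)(C)C(C)(C)C)[C@@H]2C(C)(C)CCC[C@@]21C | intermediate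
15 | bromomagnesium 6α-(tert-butyldimethylsilyloxy)-9β-vinyl-cis-4,4,8,10-tetramethyl-7-octalin-7-olate | C=C[C@H]1C(C)=C([O-])[C@H](O[Si](C)(C)C(C)(C)C)[C@@H]2C(C)(C)CCC[C@@]21C.[Mg+2].[Br-] | intermediate (not isolated)
16 | 6α-(tert-butyldimethylsilyloxy)-9β-vinyl-cis-4,4,8,10-tetramethyl-7-octalin-7-yl trifluoromethanesulfonate | C=C[C@H]1C(C)=C(OS(=O)(=O)C(F)(F)F)[C@H](O[Si](C)(C)C(C)(C)C)[C@@H]2C(C)(C)CCC[C@@]21C | intermediate
17 | 6α-(tert-butyldimethylsilyloxy)-9β-vinyl-cis-4,4,8,10-tetramethyl-7-octalin | C=C[C@H]1C(C)=C[C@H](O[Si](C)(C)C(C)(C)C)[C@@H]2C(C)(C)CCC[C@@]21C | intermediate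
18 | 9β-vinyl-cis-4,4,8,10-tetramethyl-7-octalin-6α-ol | C=C[C@H]1C(C)=C[C@H](O)[C@@H]2C(C)(C)CCC[C@@]21C | intermediate
19 | 9β-vinyl-cis-4,4,8,10-tetramethyl-7-octalin-6α-yl acetate | C=C[C@H]1C(C)=C[C@H](OC(C)=O)[C@@H]2C(C)(C)CCC[C@@]21C | intermediate
20 | 7β,8β-epoxy-9β-vinyl-cis-4,4,8,10-tetramethyldecalin-6α-yl acetate | C=C[C@H]1[C@@]4(C)O[C@H]4[C@H](OC(C)=O)[C@@H]2C(C)(C)CCC[C@@]21C | intermediate
21 | 7β,8α-dihydroxy-9β-vinyl-cis-4,4,8,10-tetramethyldecalin-6α-yl acetate | C=C[C@H]1[C@](C)(O)[C@@H](O)[C@H](OC(C)=O)[C@@H]2C(C)(C)CCC[C@@]21C | intermediate
22 | but-3-en-2-one | C=CC(C)=O | starting material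
23 | (E)-4-[(5R,6R,7S,8S,9R,10S)-6-acetoxy-7,8-dihydroxy-4,4,8,10-tetramethyl-cis-decalin-9-yl]but-3-en-2-one | CC(=O)/C=C/[C@H]1[C@](C)(O)[C@@H](O)[C@H](OC(C)=O)[C@@H]2C(C)(C)CCC[C@@]21C | target

## Step count and risks

Total: 17 steps. Longest linear sequence: 17 steps (1 → 23); the route is fully linear, with 5, 10 and 22 entering as reagents.

**Step 7 (key step).** The most likely failure is that the hindered, tetrasubstituted cyclopropane does not undergo selective oxidative addition: the catalyst may rest as an inert carbonyl complex, open the C9–C10 bond instead, or isomerise the substrate to dienes before CO is taken up. Slow turnover would also give the enolisable C5 centre and the β,γ-alkene of the product time to drift. The fallback leaves catalytic rhodium for stoichiometric iron carbonyl photochemistry, a known way of turning substituted, enantiopure alkenylcyclopropanes into cyclohexenones. It sets out from 9: irradiation with Fe(CO)5 under CO forms the alkene–Fe(CO)4 complex, which opens the less substituted proximal bond to a σ,η3-allyl iron acyl and releases the cyclohexenone on CO-driven demetallation. Without any base treatment the β,γ-enone is kept, so the sequence comes back at 11 and makes no new compound.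

**Step 3.** Carbene dimerisation may outrun addition to the hindered trisubstituted alkene, and face discrimination by the copper catalyst may be incomplete. The fallback gives up asymmetric catalysis for resolution. It sets out from 4: Rh2(OAc)4 and 5 give racemic ethyl exo-1,5,5-trimethylbicyclo[4.1.0]heptane-7-carboxylate F1; LiOH gives the racemic acid F2; crystallisation with 1-phenylethylamine, its enantiomer chosen by trial for the drawn configuration of the acid, gives the 1-phenylethylammonium (1S,6R,7S)-carboxylate F3; acidification gives (1S,6R,7S)-1,5,5-trimethylbicyclo[4.1.0]heptane-7-carboxylic acid F4; and two equivalents of MeLi convert F4 into the methyl ketone, so the route is rejoined at 8.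

**Step 10.** Hydrogen abstraction next to the silyloxy-bearing carbon may be slow, and oxygen may be delivered to the C9 end of the allyl radical or to the C8 methyl group. The fallback uses the acidity of the ketone instead of C–H abstraction. It sets out from 11: LiN(SiMe3)2 at −78 °C deprotonates the doubly activated C7 methylene and the Davis oxaziridine hydroxylates the enolate to 7-hydroxy-cis-4,4,8,10-tetramethyl-8-octalin-6-one F5 (either C7 epimer serves); LiBH(s-Bu)3 gives cis-4,4,8,10-tetramethyl-8-octalin-6α,7-diol F6; MnO2 oxidises only the allylic hydroxyl to 6α-hydroxy-cis-4,4,8,10-tetramethyl-8-octalin-7-one F7; and TBSOTf returns the route at 14.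

**Step 15.** Facial selectivity may be poor: the pseudoaxial vinyl group on the β face competes with the acetate and the C1 methylene on the α face, and an α-epoxide would lead in step 16 to the wrong diol.

**Step 17.** The vinyl group sits between two fully substituted carbons, so loading of the ruthenium carbene may be slow and self-metathesis of the enone partner and catalyst decay may win. The fallback replaces metathesis by cleavage and olefination. It sets out from 21: ozonolysis with Me2S work-up gives 6α-acetoxy-7β,8α-dihydroxy-cis-4,4,8,10-tetramethyldecalin-9β-carbaldehyde F8 (expected to rest as the lactol with O7), and the neutral stabilised ylide Ph3P=CHC(O)CH3 converts it into the E-enone, so the route is rejoined at 23.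

## Further compounds

F0 | step 7 | none | none
F1 | step 3 | racemic ethyl exo-1,5,5-trimethylbicyclo[4.1.0]heptane-7-carboxylate (one enantiomer drawn) | CCOC(=O)[C@H]1[C@@H]2C(C)(C)CCC[C@]12C
F2 | step 3 | racemic exo-1,5,5-trimethylbicyclo[4.1.0]heptane-7-carboxylic acid (one enantiomer drawn) | OC(=O)[C@H]1[C@@H]2C(C)(C)CCC[C@]12C
F3 | step 3 | 1-phenylethylammonium (1S,6R,7S)-1,5,5-trimethylbicyclo[4.1.0]heptane-7-carboxylate (hand of the amine not drawn) | CC([NH3+])c1ccccc1.[O-]C(=O)[C@H]1[C@@H]2C(C)(C)CCC[C@]12C
F4 | step 3 | (1S,6R,7S)-1,5,5-trimethylbicyclo[4.1.0]heptane-7-carboxylic acid | OC(=O)[C@H]1[C@@H]2C(C)(C)CCC[C@]12C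
F5 | step 10 | 7-hydroxy-cis-4,4,8,10-tetramethyl-8-octalin-6-one (C7 epimers) | C1=C(C)C(O)C(=O)[C@@H]2C(C)(C)CCC[C@@]21C
F6 | step 10 | cis-4,4,8,10-tetramethyl-8-octalin-6α,7-diol (C7 epimers) | C1=C(C)C(O)[C@H](O)[C@@H]2C(C)(C)CCC[C@@]21C
F7 | step 10 | 6α-hydroxy-cis-4,4,8,10-tetramethyl-8-octalin-7-one | C1=C(C)C(=O)[C@H](O)[C@@H]2C(C)(C)CCC[C@@]21C
F8 | step 17 | 6α-acetoxy-7β,8α-dihydroxy-cis-4,4,8,10-tetramethyldecalin-9β-carbaldehyde | O=C[C@H]1[C@](C)(O)[C@@H](O)[C@H](OC(C)=O)[C@@H]2C(C)(C)CCC[C@@]21C
A1 | alternative 1 | cis-hexalin C7 trimethylsilyl enol ether with C9 benzyloxymethyl | C(c1ccccc1)OC[C@H]1C(C)=C(O[Si](C)(C)C)C[C@@H]2C(C)(C)CC=C[C@@]21C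
A2 | alternative 2 | 2,6-dimethyl-1,4-benzoquinone | CC1=CC(=O)C=C(C)C1=O
A3 | alternative 2 | 4-methylpenta-1,3-diene | C=CC=C(C)C
A4 | alternative 2 | cis-2,5,5,8a-tetramethyl-4a,5,8,8a-tetrahydronaphthalene-1,4-dione | O=C1C(C)=CC(=O)[C@@H]2C(C)(C)C=CC[C@@]21C
A5 | alternative 3 | (1R,5S)-6,6-dimethylbicyclo[3.1.1]heptan-2-one (nopinone) | CC1(C)[C@H]2CCC(=O)[C@@H]1C2
A6 | alternative 3 | cis-4,4,10-trimethyl-2-octalin-8-one | C1C(=O)CC[C@@H]2C(C)(C)C=CC[C@@]21C
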